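**Plan**
- Ring A is a hexasubstituted benzene whose three C–O carbons alternate with the carbons carrying prenyl, the CH2 bridge and isobutyryl. After removal of the acyl group (Friedel–Crafts), this 1,3,5-trioxygenated ring is cut at two ring bonds, C(prenyl)–C(OH) and C(OH)–C(acyl-bearing carbon), giving a prenyl siloxyalkyne and a 3-ethoxycyclobutenone that holds ring B on C4 through the bridge CH2.
- The cyclobutenone is cut to a ketene (from a ring B propanoic acid) and ethoxyacetylene. The propanoate chain is cut from a ring B iodide (Negishi). Ring B goes back to an aromatic benzoxazepinone (Birch reductive prenylation), whose lactam carbonyl becomes the isobutyryl ketone.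
- Forward order: arene, chiral benzoxazepinone, Birch prenylation, lactam opening with i-PrLi, dienone, iodide, side chain, four-membered ring. Ring A is then built by the benzannulation, acylated and deprotected.
- Stereochemistry: the only stereocentre, the quaternary carbon of ring B, is set in the Birch alkylation by the (S)-prolinol unit tied to one ortho oxygen. It is quaternary and is not touched again. The auxiliary arm stays on as an enol ether protecting group and leaves in the last step.

Key step: step 13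

Assumption 1: the target is one tautomer of an enolised 2-acyl-2-prenyl triketone; the tautomers equilibrate, so only the quaternary carbon has to be controlled.
Assumption 2: the tethered (S)-auxiliary is taken to send prenyl bromide to the enolate face that gives the 5aR,11aS lactam (prenyl trans to the ring-fusion hydrogen). This facial sense is assumed, not established here; if the other face were preferred, (R)-prolinol would be used in step 2 and every later operation stays the same.
Shorthand in names: RB = (3S)-4-methoxy-2-{[(2S)-1-(methoxycarbonyl)pyrrolidin-2-yl]methoxy}-5-methyl-3-(2-methylpropanoyl)-3-(3-methylbut-2-enyl)-6-oxocyclohexa-1,4-dien-1-yl.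

**Route**

Step 1
Reactants: 1 5-fluoro-2-methylanisole
Product: 3 6-fluoro-2-methoxy-3-methylbenzoic acid, via aryllithium 2 (not isolated)
Conditions: n-BuLi, THF, −78 °C; CO2; aq HCl
Reagents that add atoms: carbon dioxide, O=C=O
Why: Directed ortho-metalation removes the proton flanked by fluorine and methoxy, the most acidic ring position, and carboxylation at −78 °C (below the onset of LiF loss to an aryne) installs the carbon that later becomes the isobutyryl carbonyl.

Step 2
Reactants: 3 6-fluoro-2-methoxy-3-methylbenzoic acid; 4 (S)-prolinol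
Product: 6 (6-fluoro-2-methoxy-3-methylphenyl)[(2S)-2-(hydroxymethyl)pyrrolidin-1-yl]methanone, via acid chloride 5 (not isolated)
Conditions: (COCl)2, DMF (cat.), CH2Cl2, 0 °C → rt; then 4, Et3N, CH2Cl2, 0 °C
Reagents that add atoms: none
Why: Amide formation through the acid chloride should be selective for nitrogen because the secondary amine of prolinol is far more nucleophilic than its primary hydroxyl.

Step 3
Reactants: 6 (6-fluoro-2-methoxy-3-methylphenyl)[(2S)-2-(hydroxymethyl)pyrrolidin-1-yl]methanone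
Product: 7 (11aS)-6-methoxy-7-methyl-2,3,11,11a-tetrahydro-1H,5H-pyrrolo[2,1-c][1,4]benzoxazepin-5-one
Conditions: NaH, DMF, 0 → 80 °C
Reagents that add atoms: none
Why: Intramolecular nucleophilic aromatic substitution, in which the alkoxide displaces the fluoride ortho to the carboxamide and closes the seven-membered aryl ether lactam that ties the auxiliary to one defined ortho carbon.

Step 4
Reactants: 7 (11aS)-6-methoxy-7-methyl-2,3,11,11a-tetrahydro-1H,5H-pyrrolo[2,1-c][1,4]benzoxazepin-5-one; 8 prenyl bromide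
Product: 10 (5aR,11aS)-6-methoxy-7-methyl-5a-(3-methylbut-2-enyl)-2,3,5a,8,11,11a-hexahydro-1H,5H-pyrrolo[2,1-c][1,4]benzoxazepin-5-one, via potassium enolate 9 (not isolated)
Conditions: K, NH3/THF, t-BuOH (1 equiv), −78 °C; then 8, −78 °C; NH4Cl
Reagents that add atoms: none
Why: Birch reduction–alkylation, in which two-electron reduction with one proton delivered para gives amide enolate 9 of ring-locked geometry and prenyl bromide alkylates it at carbon on the face set by the fused (S)-pyrrolidine (auxiliary control relayed from C11a), creating the quaternary stereocentre as 5aR with both enol ethers left in place; a minor diastereomer would be removed by chromatography here.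

Step 5
Reactants: 10 (5aR,11aS)-6-methoxy-7-methyl-5a-(3-methylbut-2-enyl)-2,3,5a,8,11,11a-hexahydro-1H,5H-pyrrolo[2,1-c][1,4]benzoxazepin-5-one
Product: 12 methyl (2S)-2-({[(6R)-5-methoxy-4-methyl-6-(2-methylpropanoyl)-6-(3-methylbut-2-enyl)cyclohexa-1,4-dien-1-yl]oxy}methyl)pyrrolidine-1-carboxylate, via amino ketone 11 (not isolated)
Conditions: i-PrLi, Et2O, −78 → −20 °C; aq NH4Cl; then ClCO2Me, Et3N, CH2Cl2, 0 °C
Reagents that add atoms: isopropyllithium, CC(C)[Li]; methyl chloroformate, COC(=O)Cl
Why: Ketone synthesis from a tertiary amide and an organolithium, in which the lactam carbonyl has no α-hydrogen, the tetrahedral lithium alkoxide persists until the quench and then opens the seven-membered ring to the isopropyl ketone, and the freed pyrrolidine nitrogen is capped as a methyl carbamate so that the auxiliary arm can serve as a robust enol ether protecting group (exchanging it for methyl in acidic or basic methanol would endanger the acyl group on the quaternary carbon).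

Step 6
Reactants: 12 methyl (2S)-2-({[(6R)-5-methoxy-4-methyl-6-(2-methylpropanoyl)-6-(3-methylbut-2-enyl)cyclohexa-1,4-dien-1-yl]oxy}methyl)pyrrolidine-1-carboxylate
Product: 13 methyl (2S)-2-({[(6R)-5-methoxy-4-methyl-6-(2-methylpropanoyl)-6-(3-methylbut-2-enyl)-3-oxocyclohexa-1,4-dien-1-yl]oxy}methyl)pyrrolidine-1-carboxylate
Conditions: t-BuOOH, (C5H5NH)2Cr2O7, Celite, benzene, rt
Reagents that add atoms: tert-butyl hydroperoxide, CC(C)(C)OO
Why: Chromium-mediated allylic oxidation of a Birch-derived 1,4-diene, in which the ring CH2 between two enol ether double bonds is the most activated C–H, the quaternary carbon blocks aromatisation, and the product is the cross-conjugated dienone with both oxygens now vinylogous esters.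

Step 7
Reactants: 13 methyl (2S)-2-({[(6R)-5-methoxy-4-methyl-6-(2-methylpropanoyl)-6-(3-methylbut-2-enyl)-3-oxocyclohexa-1,4-dien-1-yl]oxy}methyl)pyrrolidine-1-carboxylate
Product: 14 methyl (2S)-2-({[(6S)-2-iodo-5-methoxy-4-methyl-6-(2-methylpropanoyl)-6-(3-methylbut-2-enyl)-3-oxocyclohexa-1,4-dien-1-yl]oxy}methyl)pyrrolidine-1-carboxylate
Conditions: NIS, CH2Cl2, 0 °C, dark
Reagents that add atoms: N-iodosuccinimide, O=C1CCC(=O)N1I
Why: Electrophilic α-iodination of a vinylogous ester, whose only ring C–H is the electron-rich enol ether β-carbon and should react ahead of the isolated prenyl alkene in an aprotic medium without added acid.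

Step 8
Reactants: 14 methyl (2S)-2-({[(6S)-2-iodo-5-methoxy-4-methyl-6-(2-methylpropanoyl)-6-(3-methylbut-2-enyl)-3-oxocyclohexa-1,4-dien-1-yl]oxy}methyl)pyrrolidine-1-carboxylate
Product: 15 methyl 3-(RB)propanoate
Conditions: BrZnCH2CH2CO2Me (from BrCH2CH2CO2Me, Zn, LiCl, THF, 40 °C), Pd(OAc)2 (3 mol%), SPhos (6 mol%), THF, rt → 40 °C
Reagents that add atoms: (3-methoxy-3-oxopropyl)zinc bromide, COC(=O)CC[Zn]Br
Why: Negishi cross-coupling of an α-iodoenone with a zinc homoenolate, a reagent mild enough to leave the ketone, carbamate and vinylogous esters alone while the three-carbon chain is joined to the ring.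

Step 9
Reactants: 15 methyl 3-(RB)propanoate
Product: 16 3-(RB)propanoic acid
Conditions: Me3SnOH, ClCH2CH2Cl, 70 °C; 5% aq HCl wash
Reagents that add atoms: trimethyltin hydroxide, C[Sn](C)(C)O
Why: Tin hydroxide-mediated ester hydrolysis under near-neutral conditions should cleave only the unhindered methyl ester and avoids hydroxide or alkoxide, which could hydrolyse the vinylogous esters or expel the acyl group from the quaternary carbon by retro-Claisen aromatisation.

Step 10
Reactants: 16 3-(RB)propanoic acid; 17 ethoxyacetylene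
Product: 20 3-ethoxy-4-(RB-methyl)cyclobut-2-en-1-one as both epimers at C4 of the four-membered ring, via acid chloride 18 (not isolated), via ketene 19 (not isolated)
Conditions: Me2C=C(Cl)NMe2, CH2Cl2, 0 °C → rt; then 17 (5 equiv), Et3N (slow addition), CH2Cl2, rt
Reagents that add atoms: none
Why: Acid chloride formation under neutral conditions, dehydrochlorination to the aldoketene and its [2+2] cycloaddition with the ynol ether, in which the terminal alkyne carbon bonds to the ketene carbonyl carbon so that ethoxy ends at C3 and the ring B methylene at C4; the new CH stereocentre is uncontrolled and is lost in step 13.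

Step 11
Reactants: 8 prenyl bromide
Product: 21 5-methylhex-4-en-1-yne
Conditions: HC≡CMgBr, CuCl (5 mol%), THF, 0 °C → rt
Reagents that add atoms: ethynylmagnesium bromide, C#C[Mg]Br
Why: Copper-catalysed coupling of an alkynyl Grignard reagent with an allylic bromide should take place mainly at the primary carbon (SN2) and give the skipped enyne.

Step 12
Reactants: 21 5-methylhex-4-en-1-yne
Product: 24 triisopropyl[(5-methylhex-4-en-1-yn-1-yl)oxy]silane, via lithium acetylide 22 (not isolated), via lithium ynolate 23 (not isolated)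
Conditions: LiN(SiMe3)2 (2.1 equiv), THF, −78 °C; t-BuOOH, −78 → 0 °C; TIPSOTf, −78 → 0 °C
Reagents that add atoms: lithium tert-butyl peroxide (made in the flask from t-BuOOH and LiN(SiMe3)2), CC(C)(C)OO[Li]; triisopropylsilyl trifluoromethanesulfonate, CC(C)[Si](C(C)C)(C(C)C)OS(=O)(=O)C(F)(F)F
Why: Oxidation of a lithium acetylide to the ynolate by electrophilic oxygen transfer from the lithium peroxide, followed by silylation with the bulky silyl triflate, which should go to oxygen and not to carbon, is an established route to siloxyalkynes.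

Step 13
Reactants: 20 3-ethoxy-4-(RB-methyl)cyclobut-2-en-1-one; 24 triisopropyl[(5-methylhex-4-en-1-yn-1-yl)oxy]silane
Product: 29 3-ethoxy-2-(RB-methyl)-6-(3-methylbut-2-enyl)-5-[tri(propan-2-yl)silyloxy]phenol, via vinylketene 25 (not isolated), via vinylcyclobutenone 26 (not isolated), via dienylketene 27 (not isolated), via cyclohexadienone 28 (not isolated)
Conditions: 24 (1.5 equiv), toluene, 80 °C, then 110 °C
Reagents that add atoms: none
Why: On heating, 20 should undergo 4π electrocyclic ring opening (the C4 substituent turning outward) to vinylketene 25, whose ketene C=C adds the siloxyalkyne in a [2+2] cycloaddition to give 26. A second 4π opening gives dienylketene 27, which closes ring A by thermal disrotatory 6π electrocyclisation to cyclohexadienone 28, and tautomerisation delivers the phenol; the closest known reaction is the Danheiser benzannulation of cyclobutenones with siloxyalkynes to resorcinol monosilyl ethers. Two ring bonds are made, one at each alkyne carbon, and the other four ring atoms come from the cyclobutenone, so every substituent position is fixed by connectivity. No stereocentre is created: the cyclobutenone CH is destroyed and the ring B quaternary carbon is a remote spectator. The selectivity needed is the orientation of the [2+2] step, which the polarised ynol ether secures, since its unoxygenated carbon bonds to the electrophilic ketene carbonyl carbon and so places prenyl next to the new hydroxyl and the silyl ether next to the unsubstituted carbon. The three oxygens emerge differentiated (free hydroxyl, silyl ether, ethyl ether), and neither the ring B dienone nor the prenyl alkenes should compete with the far more nucleophilic siloxyalkyne for the ketene.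

Step 14
Reactants: 29 3-ethoxy-2-(RB-methyl)-6-(3-methylbut-2-enyl)-5-[tri(propan-2-yl)silyloxy]phenol
Product: 30 1-{2-ethoxy-4-hydroxy-3-(RB-methyl)-5-(3-methylbut-2-enyl)-6-[tri(propan-2-yl)silyloxy]phenyl}-2-methylpropan-1-one
Conditions: i-PrCOCl, TiCl4, CH2Cl2, −78 → −40 °C
Reagents that add atoms: isobutyryl chloride, CC(C)C(=O)Cl
Why: Friedel–Crafts acylation at the single ring A C–H, which lies para to the hydroxyl (held as its titanium phenoxide, so O-acylation is suppressed) and ortho to both ethers and is therefore the most nucleophilic arene position, with low temperature chosen to spare the prenyl groups, the silyl ether and the dienone.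

Step 15
Reactants: 30 1-{2-ethoxy-4-hydroxy-3-(RB-methyl)-5-(3-methylbut-2-enyl)-6-[tri(propan-2-yl)silyloxy]phenyl}-2-methylpropan-1-one
Product: 31 1-{2,4-dihydroxy-3-(RB-methyl)-5-(3-methylbut-2-enyl)-6-[tri(propan-2-yl)silyloxy]phenyl}-2-methylpropan-1-one
Conditions: BCl3, CH2Cl2, −78 → −20 °C; aq NaHCO3
Reagents that add atoms: none
Why: Chelation-assisted ether cleavage, in which BCl3 bridges the new ketone and the ortho ethoxy oxygen and chloride removes the ethyl group by SN2 at low temperature, the standard selective dealkylation of an alkyl aryl ether ortho to a carbonyl group.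

Step 16
Reactants: 31 1-{2,4-dihydroxy-3-(RB-methyl)-5-(3-methylbut-2-enyl)-6-[tri(propan-2-yl)silyloxy]phenyl}-2-methylpropan-1-one
Product: 32 1-[2,4,6-trihydroxy-3-(RB-methyl)-5-(3-methylbut-2-enyl)phenyl]-2-methylpropan-1-one
Conditions: Bu4NF, AcOH, THF, 0 °C
Reagents that add atoms: none
Why: Fluoride-induced desilylation of the aryl silyl ether, buffered with acetic acid so that no free phenoxide or basic fluoride is left to attack the base-sensitive acyl dienone.

Step 17
Reactants: 32 1-[2,4,6-trihydroxy-3-(RB-methyl)-5-(3-methylbut-2-enyl)phenyl]-2-methylpropan-1-one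
Product: 33 CNP0191741.1, (4S)-3,5-dihydroxy-6-methyl-4-(2-methylpropanoyl)-4-(3-methylbut-2-enyl)-2-{[2,4,6-trihydroxy-3-(2-methylpropanoyl)-5-(3-methylbut-2-enyl)phenyl]methyl}cyclohexa-2,5-dien-1-one
Conditions: 2 M aq HCl, THF, 40 °C
Reagents that add atoms: water, O
Why: Acid hydrolysis of the two vinylogous esters by conjugate addition of water and loss of methanol and of the auxiliary alcohol, which frees the enolised triketone of ring B without touching the quaternary stereocentre, under acid mild enough to spare the ortho-prenyl phenols.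

**Compound list**

The descriptor of the quaternary carbon changes from R to S at 14 only because iodine (and later the side chain) raises the priority of one ring branch; the spatial arrangement is the same throughout.

1 | 5-fluoro-2-methylanisole | COc1cc(F)ccc1C | starting material
2 | 6-fluoro-2-methoxy-3-methylphenyllithium | COc1c([Li])c(F)ccc1C | intermediate
3 | 6-fluoro-2-methoxy-3-methylbenzoic acid | COc1c(C(=O)O)c(F)ccc1C | intermediate
4 | (S)-prolinol | OC[C@@H]1CCCN1 | starting material
5 | 6-fluoro-2-methoxy-3-methylbenzoyl chloride | COc1c(C(=O)Cl)c(F)ccc1C | intermediate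
6 | (6-fluoro-2-methoxy-3-methylphenyl)[(2S)-2-(hydroxymethyl)pyrrolidin-1-yl]methanone | COc1c(C(=O)N2CCC[C@H]2CO)c(F)ccc1C | intermediate
7 | (11aS)-6-methoxy-7-methyl-2,3,11,11a-tetrahydro-1H,5H-pyrrolo[2,1-c][1,4]benzoxazepin-5-one | COc1c(C)ccc2OC[C@@H]3CCCN3C(=O)c12 | intermediate
8 | prenyl bromide (1-bromo-3-methylbut-2-ene) | CC(C)=CCBr | starting material
9 | potassium amide enolate of 5a,8-dihydro-7 | COC1=C(C)CC=C2OC[C@@H]3CCCN3C([O-])=C12.[K+] | intermediate
10 | (5aR,11aS)-6-methoxy-7-methyl-5a-(3-methylbut-2-enyl)-2,3,5a,8,11,11a-hexahydro-1H,5H-pyrrolo[2,1-c][1,4]benzoxazepin-5-one | COC1=C(C)CC=C2OC[C@@H]3CCCN3C(=O)[C@@]12CC=C(C)C | intermediate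
11 | 1-[(1R)-2-methoxy-3-methyl-1-(3-methylbut-2-enyl)-6-{[(2S)-pyrrolidin-2-yl]methoxy}cyclohexa-2,5-dien-1-yl]-2-methylpropan-1-one | C1C=C(OC[C@@H]2CCCN2)[C@@](CC=C(C)C)(C(=O)C(C)C)C(OC)=C1C | intermediate
12 | methyl (2S)-2-({[(6R)-5-methoxy-4-methyl-6-(2-methylpropanoyl)-6-(3-methylbut-2-enyl)cyclohexa-1,4-dien-1-yl]oxy}methyl)pyrrolidine-1-carboxylate | C1C=C(OC[C@@H]2CCCN2C(=O)OC)[C@@](CC=C(C)C)(C(=O)C(C)C)C(OC)=C1C | intermediate
13 | methyl (2S)-2-({[(6R)-5-methoxy-4-methyl-6-(2-methylpropanoyl)-6-(3-methylbut-2-enyl)-3-oxocyclohexa-1,4-dien-1-yl]oxy}methyl)pyrrolidine-1-carboxylate | O=C1C=C(OC[C@@H]2CCCN2C(=O)OC)[C@@](CC=C(C)C)(C(=O)C(C)C)C(OC)=C1C | intermediate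
14 | methyl (2S)-2-({[(6S)-2-iodo-5-methoxy-4-methyl-6-(2-methylpropanoyl)-6-(3-methylbut-2-enyl)-3-oxocyclohexa-1,4-dien-1-yl]oxy}methyl)pyrrolidine-1-carboxylate | O=C1C(I)=C(OC[C@@H]2CCCN2C(=O)OC)[C@@](CC=C(C)C)(C(=O)C(C)C)C(OC)=C1C | intermediate
15 | methyl 3-(RB)propanoate | COC(=O)CCC1=C(OC[C@@H]2CCCN2C(=O)OC)[C@@](CC=C(C)C)(C(=O)C(C)C)C(OC)=C(C)C1=O | intermediate
16 | 3-(RB)propanoic acid | OC(=O)CCC1=C(OC[C@@H]2CCCN2C(=O)OC)[C@@](CC=C(C)C)(C(=O)C(C)C)C(OC)=C(C)C1=O | intermediate
17 | ethoxyacetylene | C#COCC | starting material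
18 | 3-(RB)propanoyl chloride | ClC(=O)CCC1=C(OC[C@@H]2CCCN2C(=O)OC)[C@@](CC=C(C)C)(C(=O)C(C)C)C(OC)=C(C)C1=O | intermediate
19 | 3-(RB)prop-1-en-1-one (ketene) | O=C=CCC1=C(OC[C@@H]2CCCN2C(=O)OC)[C@@](CC=C(C)C)(C(=O)C(C)C)C(OC)=C(C)C1=O | intermediate
20 | 3-ethoxy-4-(RB-methyl)cyclobut-2-en-1-one, both epimers at C4 | CCOC1=CC(=O)C1CC2=C(OC[C@@H]3CCCN3C(=O)OC)[C@@](CC=C(C)C)(C(=O)C(C)C)C(OC)=C(C)C2=O | intermediate
21 | 5-methylhex-4-en-1-yne | CC(C)=CCC#C | intermediate
22 | (5-methylhex-4-en-1-yn-1-yl)lithium | CC(C)=CCC#C[Li] | intermediate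
23 | lithium 5-methylhex-4-en-1-yn-1-olate | CC(C)=CCC#CO[Li] | intermediate
24 | triisopropyl[(5-methylhex-4-en-1-yn-1-yl)oxy]silane | CC(C)=CCC#CO[Si](C(C)C)(C(C)C)C(C)C | intermediate
25 | 3-ethoxy-5-(RB)penta-1,3-dien-1-one (vinylketene) | CCOC(C=C=O)=CCC1=C(OC[C@@H]2CCCN2C(=O)OC)[C@@](CC=C(C)C)(C(=O)C(C)C)C(OC)=C(C)C1=O | intermediate
26 | 4-[1-ethoxy-3-(RB)prop-1-enyl]-2-(3-methylbut-2-enyl)-3-[tri(propan-2-yl)silyloxy]cyclobut-2-en-1-one | CCOC(=CCC1=C(OC[C@@H]2CCCN2C(=O)OC)[C@@](CC=C(C)C)(C(=O)C(C)C)C(OC)=C(C)C1=O)C3C(=O)C(CC=C(C)C)=C3O[Si](C(C)C)(C(C)C)C(C)C | intermediate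
27 | 5-ethoxy-2-(3-methylbut-2-enyl)-7-(RB)-3-[tri(propan-2-yl)silyloxy]hepta-1,3,5-trien-1-one (dienylketene) | CCOC(=CCC1=C(OC[C@@H]2CCCN2C(=O)OC)[C@@](CC=C(C)C)(C(=O)C(C)C)C(OC)=C(C)C1=O)C=C(O[Si](C(C)C)(C(C)C)C(C)C)C(CC=C(C)C)=C=O | intermediate
28 | 5-ethoxy-6-(RB-methyl)-2-(3-methylbut-2-enyl)-3-[tri(propan-2-yl)silyloxy]cyclohexa-2,4-dien-1-one | CCOC1=CC(O[Si](C(C)C)(C(C)C)C(C)C)=C(CC=C(C)C)C(=O)C1CC2=C(OC[C@@H]3CCCN3C(=O)OC)[C@@](CC=C(C)C)(C(=O)C(C)C)C(OC)=C(C)C2=O | intermediate
29 | 3-ethoxy-2-(RB-methyl)-6-(3-methylbut-2-enyl)-5-[tri(propan-2-yl)silyloxy]phenol | CCOc1cc(O[Si](C(C)C)(C(C)C)C(C)C)c(CC=C(C)C)c(O)c1CC2=C(OC[C@@H]3CCCN3C(=O)OC)[C@@](CC=C(C)C)(C(=O)C(C)C)C(OC)=C(C)C2=O | intermediate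
30 | 1-{2-ethoxy-4-hydroxy-3-(RB-methyl)-5-(3-methylbut-2-enyl)-6-[tri(propan-2-yl)silyloxy]phenyl}-2-methylpropan-1-one | CCOc1c(C(=O)C(C)C)c(O[Si](C(C)C)(C(C)C)C(C)C)c(CC=C(C)C)c(O)c1CC2=C(OC[C@@H]3CCCN3C(=O)OC)[C@@](CC=C(C)C)(C(=O)C(C)C)C(OC)=C(C)C2=O | intermediate
31 | 1-{2,4-dihydroxy-3-(RB-methyl)-5-(3-methylbut-2-enyl)-6-[tri(propan-2-yl)silyloxy]phenyl}-2-methylpropan-1-one | Oc1c(C(=O)C(C)C)c(O[Si](C(C)C)(C(C)C)C(C)C)c(CC=C(C)C)c(O)c1CC2=C(OC[C@@H]3CCCN3C(=O)OC)[C@@](CC=C(C)C)(C(=O)C(C)C)C(OC)=C(C)C2=O | intermediate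
32 | 1-[2,4,6-trihydroxy-3-(RB-methyl)-5-(3-methylbut-2-enyl)phenyl]-2-methylpropan-1-one | Oc1c(C(=O)C(C)C)c(O)c(CC=C(C)C)c(O)c1CC2=C(OC[C@@H]3CCCN3C(=O)OC)[C@@](CC=C(C)C)(C(=O)C(C)C)C(OC)=C(C)C2=O | intermediate
33 | CNP0191741.1, (4S)-3,5-dihydroxy-6-methyl-4-(2-methylpropanoyl)-4-(3-methylbut-2-enyl)-2-{[2,4,6-trihydroxy-3-(2-methylpropanoyl)-5-(3-methylbut-2-enyl)phenyl]methyl}cyclohexa-2,5-dien-1-one | CC(C)=CCc1c(O)c(CC2=C(O)[C@@](CC=C(C)C)(C(=O)C(C)C)C(O)=C(C)C2=O)c(O)c(C(=O)C(C)C)c1O | target

**Step count and risks**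

Total steps: 17. Longest linear sequence: 15 (steps 1–10 and 13–17); steps 11 and 12 form the short second branch.

Steps most likely to fail:

1. Step 5. The isopropyllithium may not reach the neopentyl-type lactam carbonyl and may instead abstract a bis-allylic ring proton, so that no ketone forms. The fallback sets out from 10 and builds the ketone at the aldehyde oxidation level. Reductive opening of the lactam with LiNH2BH3 (THF, 0 °C → rt) should give the amino alcohol [(2-methoxy-3-methyl-1-(3-methylbut-2-enyl)-6-{[(2S)-pyrrolidin-2-yl]methoxy}cyclohexa-2,5-dien-1-yl]methanol F1. Selective N-acylation with ClCO2Me and Et3N gives the carbamate alcohol F2. Buffered Dess–Martin oxidation (NaHCO3) gives the non-enolisable aldehyde F3. Addition of i-PrMgCl in the presence of CeCl3 gives the secondary alcohol F4 as a mixture of carbinol epimers. A second Dess–Martin oxidation comes back to the route at 12.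

2. Step 14. The activated acyl chloride may attack the prenyl double bonds, the Lewis acid may close a chroman from the phenol onto its ortho prenyl group, or the Lewis-acid-bound dienone may lose its prenyl or acyl group. The fallback carries the acyl carbon through the benzannulation and so needs no electrophilic acylation. Ethoxyacetylene 17 is lithiated (n-BuLi, THF, −78 °C) and added to isobutyraldehyde to give 1-ethoxy-4-methylpent-1-yn-3-ol F5, which is silylated (Et3SiCl, imidazole) to its triethylsilyl ether F6. Ketene 19, generated from 16 as in step 10, is trapped by F6 to give 3-ethoxy-2-[2-methyl-1-(triethylsilyloxy)propyl]-4-(RB-methyl)cyclobut-2-en-1-one F7. Heating F7 with 24 as in step 13 should give the hexasubstituted phenol F8, which carries the silylated carbinol between the two ethers. Buffered HF·pyridine removes only the alkyl triethylsilyl group to give the benzylic alcohol F9. Oxidation with MnO2 comes back to the route at 30.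

3. Step 15. BCl3 and the HCl it releases may add to the prenyl groups, cyclise them onto the neighbouring phenol oxygens, or cleave the silyl ether and the dienone substituents before the ethyl group has gone. The fallback replaces the ethyl ether by a tert-butyl ether that leaves without a separate dealkylation. tert-Butyl vinyl ether is brominated (Br2, Et2O, −78 °C) to 1,2-dibromo-1-tert-butoxyethane F10, and double dehydrobromination (NaNH2, liquid NH3) gives tert-butoxyacetylene F11. Ketene 19 (from 16 as in step 10) adds F11 to give 3-tert-butoxy-4-(RB-methyl)cyclobut-2-en-1-one F12. Benzannulation with 24 under the conditions of step 13 gives 3-tert-butoxy-2-(RB-methyl)-6-(3-methylbut-2-enyl)-5-[tri(propan-2-yl)silyloxy]phenol F13. Under the acylation conditions of step 14 the tert-butyl ether should be lost as 2-methylpropene while the ring is acylated, and the sequence comes back to the route at 31.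

Further compounds
F1 | step 5 | [(2-methoxy-3-methyl-1-(3-methylbut-2-enyl)-6-{[(2S)-pyrrolidin-2-yl]methoxy}cyclohexa-2,5-dien-1-yl]methanol, quaternary carbon as in 10 | C1C=C(OC[C@@H]2CCCN2)[C@@](CC=C(C)C)(CO)C(OC)=C1C
F2 | step 5 | methyl (2S)-2-({[6-(hydroxymethyl)-5-methoxy-4-methyl-6-(3-methylbut-2-enyl)cyclohexa-1,4-dien-1-yl]oxy}methyl)pyrrolidine-1-carboxylate | C1C=C(OC[C@@H]2CCCN2C(=O)OC)[C@@](CC=C(C)C)(CO)C(OC)=C1C
F3 | step 5 | methyl (2S)-2-({[6-formyl-5-methoxy-4-methyl-6-(3-methylbut-2-enyl)cyclohexa-1,4-dien-1-yl]oxy}methyl)pyrrolidine-1-carboxylate | C1C=C(OC[C@@H]2CCCN2C(=O)OC)[C@@](CC=C(C)C)(C=O)C(OC)=C1C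
F4 | step 5 | methyl (2S)-2-({[6-(1-hydroxy-2-methylpropyl)-5-methoxy-4-methyl-6-(3-methylbut-2-enyl)cyclohexa-1,4-dien-1-yl]oxy}methyl)pyrrolidine-1-carboxylate, carbinol epimers | C1C=C(OC[C@@H]2CCCN2C(=O)OC)[C@@](CC=C(C)C)(C(O)C(C)C)C(OC)=C1C
F5 | step 14 | 1-ethoxy-4-methylpent-1-yn-3-ol | CCOC#CC(O)C(C)C
F6 | step 14 | [(1-ethoxy-4-methylpent-1-yn-3-yl)oxy]triethylsilane | CCOC#CC(O[Si](CC)(CC)CC)C(C)C
F7 | step 14 | 3-ethoxy-2-[2-methyl-1-(triethylsilyloxy)propyl]-4-(RB-methyl)cyclobut-2-en-1-one | CCOC1=C(C(O[Si](CC)(CC)CC)C(C)C)C(=O)C1CC2=C(OC[C@@H]3CCCN3C(=O)OC)[C@@](CC=C(C)C)(C(=O)C(C)C)C(OC)=C(C)C2=O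
F8 | step 14 | 3-ethoxy-4-[2-methyl-1-(triethylsilyloxy)propyl]-2-(RB-methyl)-6-(3-methylbut-2-enyl)-5-[tri(propan-2-yl)silyloxy]phenol | CCOc1c(C(O[Si](CC)(CC)CC)C(C)C)c(O[Si](C(C)C)(C(C)C)C(C)C)c(CC=C(C)C)c(O)c1CC2=C(OC[C@@H]3CCCN3C(=O)OC)[C@@](CC=C(C)C)(C(=O)C(C)C)C(OC)=C(C)C2=O
F9 | step 14 | 3-ethoxy-4-(1-hydroxy-2-methylpropyl)-2-(RB-methyl)-6-(3-methylbut-2-enyl)-5-[tri(propan-2-yl)silyloxy]phenol | CCOc1c(C(O)C(C)C)c(O[Si](C(C)C)(C(C)C)C(C)C)c(CC=C(C)C)c(O)c1CC2=C(OC[C@@H]3CCCN3C(=O)OC)[C@@](CC=C(C)C)(C(=O)C(C)C)C(OC)=C(C)C2=O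
F10 | step 15 | 1,2-dibromo-1-tert-butoxyethane | CC(C)(C)OC(Br)CBr
F11 | step 15 | tert-butoxyacetylene | CC(C)(C)OC#C
F12 | step 15 | 3-tert-butoxy-4-(RB-methyl)cyclobut-2-en-1-one, both epimers at C4 | CC(C)(C)OC1=CC(=O)C1CC2=C(OC[C@@H]3CCCN3C(=O)OC)[C@@](CC=C(C)C)(C(=O)C(C)C)C(OC)=C(C)C2=O
F13 | step 15 | 3-tert-butoxy-2-(RB-methyl)-6-(3-methylbut-2-enyl)-5-[tri(propan-2-yl)silyloxy]phenol | CC(C)(C)Oc1cc(O[Si](C(C)C)(C(C)C)C(C)C)c(CC=C(C)C)c(O)c1CC2=C(OC[C@@H]3CCCN3C(=O)OC)[C@@](CC=C(C)C)(C(=O)C(C)C)C(OC)=C(C)C2=O
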